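**Retrosynthetic overview**

- The strategy rests on the fully substituted oxazole (O1, C2 carrying the pyrrol-2-yl, N3, C4 carrying iodine, C5 carrying the indol-3-yl). It is opened at the O1–C5 bond to a 1-acyl-5-iodo-4-(indol-3-yl)-1,2,3-triazole that loses dinitrogen, so the C4–I bond exists before the oxazole does.
- The acyltriazole comes from N-acylation of an NH-iodotriazole with 1-tosylpyrrole-2-carbonyl chloride. The iodotriazole comes from a copper-catalysed cycloaddition of a 3-(iodoethynyl)indole with azidomethyl pivalate.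
- The iodoalkyne is reached from 6-bromo-4-methoxyindole by C3 iodination, N-tosylation, a Sonogashira coupling selective for C–I over C–Br, and desilylative iodination.
- Ring order: indole and pyrrole are bought intact, the triazole is built on the indole C3 alkyne, the oxazole is formed last from the triazole, and both N-tosyl groups are removed at the end.

Key step: step 11

Remark: an N-acyl-1,2,3-triazole is an equilibrating set of N-acyl isomers; the product of step 10 is drawn as the isomer acylated on the nitrogen next to the C–I carbon, the one that leads on to the oxazole.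

**Route**

Step 1
Reactants: 1 6-bromo-4-methoxy-1H-indole
Product: 2 6-bromo-3-iodo-4-methoxy-1H-indole
Conditions: I2, KOH, DMF, rt; aq. NaHSO3 work-up; used crude, kept from light
Reagents that add atoms: iodine, II
Why: Electrophilic aromatic substitution at C3, the most nucleophilic indole position, should outrun attack on the methoxy-activated benzo ring, and the aryl bromide and methyl ether are untouched.

Step 2
Reactants: 2 6-bromo-3-iodo-4-methoxy-1H-indole
Product: 3 6-bromo-3-iodo-4-methoxy-1-tosylindole
Conditions: NaH, TsCl, THF, 0 °C to rt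
Reagents that add atoms: p-toluenesulfonyl chloride, Cc1ccc(cc1)S(Cl)(=O)=O
Why: N-Sulfonylation of the indolyl anion stabilises the labile 3-iodoindole and deactivates the indole toward the later iodine electrophile and acid chloride, while C–I and C–Br stay intact.

Step 3
Reactants: 3 6-bromo-3-iodo-4-methoxy-1-tosylindole; 4 ethynyltrimethylsilane
Product: 5 6-bromo-4-methoxy-1-tosyl-3-(trimethylsilylethynyl)indole
Conditions: PdCl2(PPh3)2 (3 mol %), CuI (5 mol %), Et3N/THF, rt
Reagents that add atoms: none
Why: Sonogashira coupling: oxidative addition of zerovalent palladium into the C3–I bond is much faster than into the C6–Br bond at room temperature, so only the iodide should be alkynylated.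

Step 4
Reactants: 5 6-bromo-4-methoxy-1-tosyl-3-(trimethylsilylethynyl)indole
Product: 6 6-bromo-3-(iodoethynyl)-4-methoxy-1-tosylindole
Conditions: NIS, AgF, MeCN, rt, dark
Reagents that add atoms: N-iodosuccinimide, O=C1CCC(=O)N1I
Why: Desilylative iodination: fluoride-assisted formation of a silver acetylide and its capture by NIS gives the 1-iodoalkyne without any base that would endanger the N-tosyl group, and the sulfonylated indole is too deactivated for ring iodination under these neutral conditions.

Step 5
Reactants: 6 6-bromo-3-(iodoethynyl)-4-methoxy-1-tosylindole; 7 azidomethyl pivalate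
Product: 8 [4-(6-bromo-4-methoxy-1-tosylindol-3-yl)-5-iodo-1,2,3-triazol-1-yl]methyl pivalate
Conditions: CuI (5 mol %), tris[(1-tert-butyl-1H-1,2,3-triazol-4-yl)methyl]amine (5 mol %), THF, rt
Reagents that add atoms: none
Why: The copper-catalysed iodoalkyne–azide cycloaddition with CuI and a tris(triazolylmethyl)amine ligand keeps the C–I bond and gives only the 1,4,5-trisubstituted 5-iodotriazole, which fixes iodine on the carbon that becomes oxazole C4.

Step 6
Reactants: 8 [4-(6-bromo-4-methoxy-1-tosylindol-3-yl)-5-iodo-1,2,3-triazol-1-yl]methyl pivalate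
Product: 9 6-bromo-3-(5-iodo-1H-1,2,3-triazol-4-yl)-4-methoxy-1-tosylindole
Conditions: NaOH (2.2 equiv), MeOH/H2O, 0 °C, 15–20 min; then 1 M HCl to pH 5
Reagents that add atoms: none
Why: Hydroxide cleaves the pivalate ester and the resulting N-hydroxymethyl triazole sheds formaldehyde to give the NH-triazole; at 0 °C and short contact time the more slowly cleaved indole N-tosyl group should survive.

Step 7
Reactants: 10 pyrrole-2-carboxaldehyde
Product: 11 1-tosylpyrrole-2-carboxaldehyde
Conditions: NaH, TsCl, THF, 0 °C to rt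
Reagents that add atoms: p-toluenesulfonyl chloride, Cc1ccc(cc1)S(Cl)(=O)=O
Why: N-Sulfonylation of the pyrrolyl anion, made easy by the acidifying 2-formyl group, protects the pyrrole nitrogen and deactivates the ring for the steps that follow.

Step 8
Reactants: 11 1-tosylpyrrole-2-carboxaldehyde
Product: 12 1-tosylpyrrole-2-carboxylic acid
Conditions: NaClO2, NaH2PO4, 2-methyl-2-butene, t-BuOH/H2O, rt
Reagents that add atoms: sodium chlorite, [Na+].[O-]Cl=O
Why: Pinnick oxidation converts the aldehyde into the acid under buffered conditions, with 2-methyl-2-butene scavenging the hypochlorous acid that could otherwise chlorinate the pyrrole.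

Step 9
Reactants: 12 1-tosylpyrrole-2-carboxylic acid
Product: 13 1-tosylpyrrole-2-carbonyl chloride
Conditions: (COCl)2, DMF (cat.), CH2Cl2, 0 °C to rt; evaporated and used crude
Reagents that add atoms: oxalyl chloride, O=C(Cl)C(Cl)=O
Why: Vilsmeier-type activation of the acid by oxalyl chloride and catalytic DMF gives the acid chloride with only gaseous by-products, and the N-sulfonyl pyrrole tolerates the HCl formed.

Step 10
Reactants: 9 6-bromo-3-(5-iodo-1H-1,2,3-triazol-4-yl)-4-methoxy-1-tosylindole; 13 1-tosylpyrrole-2-carbonyl chloride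
Product: 14 [4-(6-bromo-4-methoxy-1-tosylindol-3-yl)-5-iodo-1,2,3-triazol-1-yl](1-tosylpyrrol-2-yl)methanone
Conditions: Et3N, CH2Cl2, 0 °C to rt; amine salt filtered off, filtrate concentrated and used at once
Reagents that add atoms: none
Why: N-Acylation of the acidic NH-triazole, as its triazolide with Et3N, by the acid chloride; the indole and pyrrole nitrogens are blocked as sulfonamides so only the triazole reacts, and the moisture-sensitive isomer mixture is carried on because the isomers interconvert on heating.

Step 11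
Reactants: 14 [4-(6-bromo-4-methoxy-1-tosylindol-3-yl)-5-iodo-1,2,3-triazol-1-yl](1-tosylpyrrol-2-yl)methanone
Product: 15 5-(6-bromo-4-methoxy-1-tosylindol-3-yl)-4-iodo-2-(1-tosylpyrrol-2-yl)oxazole (bis-N-tosyl breitfussin A)
Conditions: dry PhMe, 100 °C, Ar (Zn(OTf)2, 10 mol %, added only if conversion stalls)
Reagents that add atoms: none
Why: The N1-acyl isomer, replenished from the N2-acyl isomer by acyl transfer, opens at its N1–N2 bond to an alpha-diazo N-acylimidoyl iodide, which loses dinitrogen to leave an imino carbene (a vinyl cation under acid) on the indolyl-bearing carbon. The acyl oxygen then bonds to that carbon in a 1,5-electrocyclisation (formally a 5-endo closure), which makes the O1–C5 bond and closes the oxazole ring with iodine already on C4 and the pyrrole on C2. The reaction type is the known thermal or acid-promoted denitrogenative conversion of 1-acyl-1,2,3-triazoles into oxazoles, a relative of the Huisgen acyltetrazole-to-oxadiazole reaction; a 5-iodo-4-(indol-3-yl) member of the class is untried, which is why the Lewis acid is held in reserve to speed acyl migration and ring opening. No stereocentre is formed. The selectivity needed is reaction through the isomer acylated next to the C–I carbon: only that isomer places the diazo group and the electron-poor centre on the carbon stabilised by indole C3, whereas the isomer acylated next to the indolyl carbon would need a diazo group or cation on the iodine-bearing carbon and is crowded by the peri 4-methoxy group.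

Step 12
Reactants: 15 5-(6-bromo-4-methoxy-1-tosylindol-3-yl)-4-iodo-2-(1-tosylpyrrol-2-yl)oxazole
Product: 16 5-(6-bromo-4-methoxy-1H-indol-3-yl)-4-iodo-2-(1H-pyrrol-2-yl)oxazole (breitfussin A)
Conditions: Cs2CO3, MeOH/THF, rt to 40 °C
Reagents that add atoms: none
Why: Methoxide generated by Cs2CO3 in methanol attacks sulfur of both N-sulfonyl azoles (N–S cleavage) and frees the indole and pyrrole NH groups; the aryl bromide, the iodooxazole and the methyl ether are inert to these conditions.

**Compound list**

1 | 6-bromo-4-methoxy-1H-indole | COc1cc(Br)cc2[nH]ccc12 | starting material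
2 | 6-bromo-3-iodo-4-methoxy-1H-indole | COc1cc(Br)cc2[nH]cc(I)c12 | intermediate
3 | 6-bromo-3-iodo-4-methoxy-1-tosylindole | COc1cc(Br)cc2n(S(=O)(=O)c3ccc(C)cc3)cc(I)c12 | intermediate
4 | ethynyltrimethylsilane | C#C[Si](C)(C)C | starting material
5 | 6-bromo-4-methoxy-1-tosyl-3-(trimethylsilylethynyl)indole | COc1cc(Br)cc2n(S(=O)(=O)c3ccc(C)cc3)cc(C#C[Si](C)(C)C)c12 | intermediate
6 | 6-bromo-3-(iodoethynyl)-4-methoxy-1-tosylindole | COc1cc(Br)cc2n(S(=O)(=O)c3ccc(C)cc3)cc(C#CI)c12 | intermediate
7 | azidomethyl pivalate | CC(C)(C)C(=O)OCN=[N+]=[N-] | starting material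
8 | [4-(6-bromo-4-methoxy-1-tosylindol-3-yl)-5-iodo-1,2,3-triazol-1-yl]methyl pivalate | COc1cc(Br)cc2n(S(=O)(=O)c3ccc(C)cc3)cc(-c3nnn(COC(=O)C(C)(C)C)c3I)c12 | intermediate
9 | 6-bromo-3-(5-iodo-1H-1,2,3-triazol-4-yl)-4-methoxy-1-tosylindole | COc1cc(Br)cc2n(S(=O)(=O)c3ccc(C)cc3)cc(-c3nn[nH]c3I)c12 | intermediate
10 | pyrrole-2-carboxaldehyde | O=Cc1ccc[nH]1 | starting material
11 | 1-tosylpyrrole-2-carboxaldehyde | Cc1ccc(cc1)S(=O)(=O)n1cccc1C=O | intermediate
12 | 1-tosylpyrrole-2-carboxylic acid | Cc1ccc(cc1)S(=O)(=O)n1cccc1C(O)=O | intermediate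
13 | 1-tosylpyrrole-2-carbonyl chloride | Cc1ccc(cc1)S(=O)(=O)n1cccc1C(Cl)=O | intermediate
14 | [4-(6-bromo-4-methoxy-1-tosylindol-3-yl)-5-iodo-1,2,3-triazol-1-yl](1-tosylpyrrol-2-yl)methanone | COc1cc(Br)cc2n(S(=O)(=O)c3ccc(C)cc3)cc(-c3nnn(C(=O)c4cccn4S(=O)(=O)c4ccc(C)cc4)c3I)c12 | intermediate
15 | 5-(6-bromo-4-methoxy-1-tosylindol-3-yl)-4-iodo-2-(1-tosylpyrrol-2-yl)oxazole | COc1cc(Br)cc2n(S(=O)(=O)c3ccc(C)cc3)cc(-c3oc(-c4cccn4S(=O)(=O)c4ccc(C)cc4)nc3I)c12 | intermediate
16 | 5-(6-bromo-4-methoxy-1H-indol-3-yl)-4-iodo-2-(1H-pyrrol-2-yl)oxazole (breitfussin A) | COc1cc(Br)cc2[nH]cc(-c3oc(-c4ccc[nH]4)nc3I)c12 | target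

**Step count**

Total steps: 12. Longest linear sequence: 9 steps (steps 1–6, then 10–12); steps 7–9 make the acid chloride in a side branch.

**Steps most likely to fail**

1. Step 11. The acyl group may stay on the central triazole nitrogen and not funnel through the reactive isomer. The ring-opened imidoyl iodide may instead be hydrolysed by trace water, or a 1,2-shift of iodine to a ketenimine may compete with closure on oxygen. The fallback builds the oxazole by cross-coupling, sets out from 3 and returns at 16.
   - Suzuki–Miyaura coupling of 3 at its C–I bond with commercial 5-(4,4,5,5-tetramethyl-1,3,2-dioxaborolan-2-yl)-2-(triisopropylsilyl)oxazole (Pd(dppf)Cl2, K3PO4, dioxane/H2O, 60 °C) should give 5-(6-bromo-4-methoxy-1-tosylindol-3-yl)-2-(triisopropylsilyl)oxazole F1.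
   - Bu4NF buffered with AcOH in THF removes the C2 silyl group to give 5-(6-bromo-4-methoxy-1-tosylindol-3-yl)oxazole F2.
   - Excess LiN(SiMe3)2 and I2 in THF at −78 °C iodinate C2 and, through the ring-opened isocyano enolate, C4, to give 5-(6-bromo-4-methoxy-1-tosylindol-3-yl)-2,4-diiodooxazole F3.
   - A second Suzuki–Miyaura coupling with 1-Boc-pyrrole-2-boronic acid (Pd(PPh3)4, aq. Na2CO3, DME, 50 °C), selective for the more electron-poor C2–I bond, gives tert-butyl 2-[5-(6-bromo-4-methoxy-1-tosylindol-3-yl)-4-iodooxazol-2-yl]pyrrole-1-carboxylate F4.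
   - Cs2CO3 in MeOH/THF then removes the N-tosyl and N-Boc groups together and delivers 16.

2. Step 5. The cycloaddition may stall at the alkyne crowded by the peri 4-methoxy group, or iodine may be lost by reduction of the iodoalkyne or protonation of the cuprated triazole. The fallback puts iodine on after the triazole is made, sets out from 5 and returns at 9.
   - K2CO3 in MeOH/THF at 0 °C removes the silyl group of 5 to give 6-bromo-3-ethynyl-4-methoxy-1-tosylindole F5.
   - Standard copper-catalysed azide–alkyne cycloaddition with 7 (CuSO4·5H2O, sodium ascorbate, t-BuOH/H2O, rt) gives [4-(6-bromo-4-methoxy-1-tosylindol-3-yl)-1,2,3-triazol-1-yl]methyl pivalate F6.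
   - Brief NaOH in MeOH/H2O at 0 °C gives 6-bromo-4-methoxy-3-(1H-1,2,3-triazol-4-yl)-1-tosylindole F7.
   - Electrophilic iodination of the triazolide at its free carbon (I2, K2CO3, DMF, rt) gives 9.

3. Step 6. The indole N-tosyl group may be lost prematurely during the basic methanolysis, since both groups are base-labile; the resulting mixture would acylate unselectively. The fallback uses an acid-labile triazole substituent, sets out from 6 and returns at 9.
   - Cycloaddition of 6 with 4-methoxybenzyl azide under the step 5 conditions gives 6-bromo-3-[5-iodo-1-(4-methoxybenzyl)-1,2,3-triazol-4-yl]-4-methoxy-1-tosylindole F8.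
   - Acidolysis of the 4-methoxybenzyl group (TFA, anisole, 65 °C), which leaves the sulfonamide untouched, gives 9.

**Further compounds**

F1 | step 11 | 5-(6-bromo-4-methoxy-1-tosylindol-3-yl)-2-(triisopropylsilyl)oxazole | COc1cc(Br)cc2n(S(=O)(=O)c3ccc(C)cc3)cc(-c3cnc(o3)[Si](C(C)C)(C(C)C)C(C)C)c12
F2 | step 11 | 5-(6-bromo-4-methoxy-1-tosylindol-3-yl)oxazole | COc1cc(Br)cc2n(S(=O)(=O)c3ccc(C)cc3)cc(-c3cnco3)c12
F3 | step 11 | 5-(6-bromo-4-methoxy-1-tosylindol-3-yl)-2,4-diiodooxazole | COc1cc(Br)cc2n(S(=O)(=O)c3ccc(C)cc3)cc(-c3oc(I)nc3I)c12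
F4 | step 11 | tert-butyl 2-[5-(6-bromo-4-methoxy-1-tosylindol-3-yl)-4-iodooxazol-2-yl]pyrrole-1-carboxylate | COc1cc(Br)cc2n(S(=O)(=O)c3ccc(C)cc3)cc(-c3oc(-c4cccn4C(=O)OC(C)(C)C)nc3I)c12
F5 | step 5 | 6-bromo-3-ethynyl-4-methoxy-1-tosylindole | COc1cc(Br)cc2n(S(=O)(=O)c3ccc(C)cc3)cc(C#C)c12
F6 | step 5 | [4-(6-bromo-4-methoxy-1-tosylindol-3-yl)-1,2,3-triazol-1-yl]methyl pivalate | COc1cc(Br)cc2n(S(=O)(=O)c3ccc(C)cc3)cc(-c3cn(COC(=O)C(C)(C)C)nn3)c12
F7 | step 5 | 6-bromo-4-methoxy-3-(1H-1,2,3-triazol-4-yl)-1-tosylindole | COc1cc(Br)cc2n(S(=O)(=O)c3ccc(C)cc3)cc(-c3c[nH]nn3)c12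
F8 | step 6 | 6-bromo-3-[5-iodo-1-(4-methoxybenzyl)-1,2,3-triazol-4-yl]-4-methoxy-1-tosylindole | COc1cc(Br)cc2n(S(=O)(=O)c3ccc(C)cc3)cc(-c3nnn(Cc4ccc(OC)cc4)c3I)c12
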